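The target comes from a charge of substrate with other conformer beside it, and the number to watch in each flask is its count: the clock constant for target, reckoned below, times the time spent at each temperature.

| setting | teal | violet | elm | cedar | ash | larch |
|---|---|---|---|---|---|---|
| substrate | 13 mM | 30 mM | 20 mM | 20 mM | 20 mM | 20 mM |
| other conformer | 0.25 equiv | 0.25 equiv | 0.250 equiv | 0.250 equiv | 0.250 equiv | 0.250 equiv |
| temperature | −10 °C | 25 °C | 25 °C | 55 °C | −5 °C |  |
| remark | run made earlier | run made earlier |  |  |  | at −5 °C until 20 min, from then on at 55 °C |
| time |  |  | 40 min | 40 min | 40 min | 40 min |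

| run | time / min | target / % | substrate / % |
|---|---|---|---|
| teal | 25.0 | 1.4 | 79.7 |
| teal | 60.0 | 1.1 | 77.9 |
| teal | 120 | 1.3 | 79.2 |
| teal | 180 | 2.2 | 77.1 |
| violet | 4.00 | 5.3 | 81.2 |
| violet | 12.0 | 14.1 | 69.8 |
| violet | 20.0 | 21.2 | 61.5 |
| violet | 30.0 | 31.9 | 48.7 |

(readings scatter by 1 percentage point)

- the best flask by amount of target, in percent of the substrate and other conformer together charged; "all alike" if 1.5 percentage points covers them all (elm / cedar / ash / larch / all alike)
- amount of target at the end, in percent of the substrate and other conformer together charged, elm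
- amount of target at the end, in percent of the substrate and other conformer together charged, cedar
- amount of target at the end, in percent of the substrate and other conformer together charged, ash
- amount of target at the end, in percent of the substrate and other conformer together charged, larch

- the numbers in the tables scatter by 1 percentage point (one standard deviation)
- in a conversion other conformer counts as not yet reacted

The charged pool is the limiting reagent, and the violet run opens its books with 80.0 % as substrate and 20.0 % as other conformer. At 4.00 min the substrate and target columns sum to 86.5 %, more than the substrate charged, so some other conformer has already crossed into them. At 30.0 min they sum to 80.6 %, and 19.4 % stands unread. The reckoning here takes the mean of those sums, 83.6 %, as the ceiling on target.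

The target entry is then a first-order clock. Between the first and last violet readings, target gained per minute over mean substrate gives 0.0158 min⁻¹. The last teal reading gives 1.59 × 10⁻⁴ min⁻¹, though it carries a scatter of 1 percentage point on 2.2 %. Together they give the clock's temperature slope, an apparent activation energy, of 85.7 kJ mol⁻¹.

A flask's count is its clock constant times its time, and target is the ceiling times one minus exp(−count). Elm comes to 39.1 %. Ash, with 3.29 × 10⁻⁴ min⁻¹, comes to 1.09 %. At 55 °C the clock runs at 0.372 min⁻¹, so the hot part of larch counts 7.43 and its cold hold 0.00658. Cedar counts 14.9. Both counts put target at the ceiling of 83.6 %, so this reckoning leaves cedar and larch level.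

The forecast differs a little: 40 %, 80 %, 2 % and 82 % for elm, cedar, ash and larch, with larch best. Its choice rests on this: “Any heat-driven loss of target slightly favours larch, a tentative call.”

The simulation gives larch: elm 37.9 %, cedar 78.1 %, ash 0.615 %, larch 83.8 %.

    target ⇌ isomer of the product (K = 1.30, k = 4.90 × 10⁻⁶ s⁻¹, Ea = 93.0 kJ mol⁻¹, ΔH = −32.0 kJ mol⁻¹)
    other conformer ⇌ dormant form (K = 104, k = 1.56 × 10⁻⁴ s⁻¹, Ea = 83.0 kJ mol⁻¹, ΔH = −45.0 kJ mol⁻¹)
    substrate ⇌ other conformer (K = 0.104, k = 3.69 × 10⁻⁴ s⁻¹, Ea = 94.0 kJ mol⁻¹, ΔH = −40.0 kJ mol⁻¹)
    other conformer → isomer of the product (k = 9.53 × 10⁻⁴ s⁻¹, Ea = 78.0 kJ mol⁻¹)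
    substrate → target (k = 2.57 × 10⁻⁴ s⁻¹, Ea = 97.0 kJ mol⁻¹)
    (constants at 25 °C)

Larch ends with substrate 0.0152 % and target 83.8 %. Cedar held target 84.2 % at 20.0 min but 78.1 % at 40.0 min, while its isomer of the product rose from 15.0 % to 21.3 %. The lead of larch over cedar, 5.7 points, is wider than the margin of 1.5 points. For a repeat of ash at 10 °C, the same slope reckons the clock at 0.00252 min⁻¹, for a count of 0.101. That reckons target at 8.02 %, more than the 5.94 % this neighbour flask holds.

All runs come from a simulation from invented constants, noise included.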